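The ratio of the two forward constants, target over isomer of the product, is the selectivity factor of these flasks, and 1 marks the even division against which each flask is read.

    starting material + partner ⇌ target (K1 = 12 L mol⁻¹, k1 = 0.024 L mol⁻¹ s⁻¹, Ea1 = 66.0 kJ mol⁻¹, ΔH1 = −1.00 kJ mol⁻¹)
    starting material + partner ⇌ isomer of the product (K2 = 170 L mol⁻¹, k2 = 0.010 L mol⁻¹ s⁻¹, Ea2 = 49.0 kJ mol⁻¹, ΔH2 = 27.0 kJ mol⁻¹)
    target + catalyst ⇌ isomer of the product + catalyst, rate k3*[catalyst]*[target] forward; the back reaction follows from the equilibrium constant (k3 = 0.64 L mol⁻¹ s⁻¹, Ea3 = 37.0 kJ mol⁻¹)
    partner + precatalyst → catalyst + spent reagent (k4 = 0.0037 L mol⁻¹ s⁻¹, Ea4 = 74.0 kJ mol⁻¹)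
    (constants at 25 °C)

| flask | starting material | partner | precatalyst | temperature | time |
|---|---|---|---|---|---|
| grey | 0.80 M | 1.00 equiv | 1 mol% | 25 °C | 4.0 min |
| blue | 0.80 M | 1.00 equiv | 1 mol% | −5 °C | 4.0 min |
| ochre | 0.80 M | 1.00 equiv | 1 mol% | −35 °C | 4.0 min |

1. which flask leads in amount of target, in percent of the starting material charged ("all alike" within 1.5 percentage points) (grey / blue / ochre / all alike)
2. how much target is there at the end, in percent of the starting material charged: grey
3. how much target is there at the end, in percent of the starting material charged: blue
4. how much target is there at the end, in percent of the starting material charged: ochre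

- constants are those at 25 °C; use the activation energies and enthalpies for any other temperature

Cooling lowers the factor, because the way to target has the higher barrier. It stands at 2.40 in grey. In blue the forward constants become 0.00122 L mol⁻¹ s⁻¹ and 0.00110 L mol⁻¹ s⁻¹, so the factor is 1.11. In ochre they become 2.93 × 10⁻⁵ L mol⁻¹ s⁻¹ and 6.87 × 10⁻⁵ L mol⁻¹ s⁻¹, so it is 0.426.

The first way of this reckoning runs forward, with no step reversed. Starting material and partner are charged equal and fall together, so conversion is clock/(1 + clock), where the clock is the sum of the forward constants times the starting concentration times the time. Target takes its share of that conversion. Catalyst then moves target on to the isomer. Half of its end amount serves as its mean, and target survives as exp(−exposure). This exposure is reckoned for grey; the lines for blue and ochre carry none.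

grey: clock = 6.53; precatalyst opened = 22.0 %; exposure = 0.135
grey: target = 53.5 %, isomer of the product = 33.2 %
blue: clock = 0.445, target = 0.130 M, which is 16.2 %
ochre: clock = 0.0188, target = 0.00442 M, which is 0.552 %

The second way asks what the step to target can hold. The ceiling is the target standing at equilibrium with the material m outside the isomer of the product, partner equal to starting material:

ceiling = m − (√(1 + 4·K·m) − 1)/(2·K)
grey: m = 0.534 M, K = 12 L mol⁻¹, ceiling = 0.361 M

The two ways part in grey. The first way leaves 13.3 % starting material, and its target is then 3.16 times the equilibrium value for that remainder, so the first way is the one that cheats. The ceiling stands for grey at 45.1 %, and grey leads.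

In blue, with K = 12.6 L mol⁻¹ and m = 0.684 M, the ceiling is 0.487 M. Forward target lies below it, so the forward figure stands there.

The forecast gives 50 % for grey, 16 % for blue and 0.55 % for ochre, and names grey: “the warm flask wins clearly within this short time”. Its grey figure lies above the ceiling reckoned here.

The flasks end at 43.1 % target in grey, 16.0 % in blue and 0.552 % in ochre, and grey leads. The forecast's grey figure is what every back reaction struck out gives. Grey holds 0.345 M target beside 20.8 % of the charged starting material at 4.00 min, so its target stands at 1.03 times the equilibrium value for that remainder, against the reckoned ceiling of 0.361 M.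

The grey recipe at 0.25 mol% precatalyst has its exposure cut to 0.0337, which puts 0.580 M outside the isomer and the ceiling at 49.7 %. That flask, computed, holds 47.9 % target.

All constants were drawn at random within sensible limits; the run is a simulation.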